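**Slow flasks.** The beta run was slow: by 21 min it had turned 49.3 % of its Z into J, with G charged at 6.00 % of its Z.

| flask | Z | G | time |
|---|---|---|---|
| epsilon | 150 mM | 4.50 mM |  |
| beta | 75.0 mM | 4.50 mM |  |
| alpha | 150 mM | 9.00 mM |  |
| eta | 220 mM | 4.50 mM |  |
| theta | 75.0 mM | 1.50 mM | 21 min |

| run | time / min | [J] / mM |
|---|---|---|
| epsilon run | 0.84 | 4.2 |
| epsilon run | 1.9 | 7.7 |
| epsilon run | 4.2 | 16.8 |
| epsilon run | 9.4 | 34.7 |
| epsilon run | 21 | 69.3 |
| beta run | 0.84 | 3.0 |
| beta run | 1.9 | 4.1 |
| beta run | 4.2 | 9.1 |
| beta run | 9.4 | 19.2 |
| beta run | 21 | 37.0 |
| alpha run | 0.84 | 5.7 |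
| alpha run | 1.9 | 15.3 |
| alpha run | 4.2 | 31.0 |
| alpha run | 9.4 | 62.4 |
| alpha run | 21 | 109.2 |
| eta run | 0.84 | 4.2 |
| eta run | 1.9 | 9.1 |
| eta run | 4.2 | 19.5 |
| eta run | 9.4 | 42.2 |
| eta run | 21 | 90.6 |

(scatter of a reading: 0.8 mM)

- Overall: Z -> J, with G as catalyst.
- Constant volume, constant temperature.
- Bound and free are read together.
- An order is taken over about fifteen percent of the charge, up and down.

1. reaction order in [G] at the outset, round the charge of the epsilon run, defined at two percent of the Z turned into J
2. reaction order in [Z] at the outset, round the charge of the epsilon run, defined at two percent of the Z turned into J (one fixed amount of J, the same in the runs compared)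
3. the beta run starts with 75.0 mM less of Z than the epsilon run, and with no J. Compared where both hold the same amount of Z, once fifteen percent of what the beta run was charged with has turned into J, is the beta run faster, slower or alike (within a tenth)?
4. J in the theta run at 21 min, as a share of the Z charged
5. which of these the readings show (the substrate pairs with itself / the product kills the catalyst / the product speeds the reaction / the substrate is lost by itself / the catalyst dies by itself)

**Bench rule.** At the bench I called a flask with steady G pseudo-first-order in Z: the fraction of Z left follows the dose, meaning G charged times minutes, whatever the charge of Z. I first wrote the balance of G, the reagent charged in the smaller amount, with free and bound read together. I took it as steady if equal doses gave equal J. The alpha run at 9.4 min had 0.895 of the dose of the epsilon run at 21 min, and its J stood at 0.900 of that run's J, so in my reckoning I kept G steady.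

The last reading of the beta run gave 5.78 M·s, and I named this the halving dose, the G charged times the minutes that halve the Z of a given charge. The reading of the beta run at 9.4 min gave 5.95 M·s, so between these two readings of the beta run the rule stood.

**The border.** The rule broke between charges. The eta run, with 2.93 times the Z of the beta run, had turned a smaller share at 21 min, 41.2 %. Its halving dose read 7.41 M·s, larger than that of the beta run. A halving dose therefore belongs to one charge of Z.

**My reckoning.** The theta run has the charge of Z of the beta run, 75.0 mM, so I used the halving dose of the beta run for it. Its dose of 1.89 M·s gave me 20.3 % of its Z as J.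

**The result.** The forecast gave 1, 0.62, alike, 20 % and the substrate pairs with itself, holding that “neither product nor time matters”. The flask gave 0.98 for the order in G, 0.62 for the order in Z, alike for the comparison, 21.1 % for the theta run, and the substrate pairs with itself.

    G + Z ⇌ GZ, settled at all times (7.350 M⁻¹)
    GZ + Z ⇌ GZ2, settled at all times (125.0 M⁻¹)
    GZ2 → J + GZ (2.166 min⁻¹)
    2 Z ⇌ Z2, settled at all times (61.80 M⁻¹)

**Why it held.** The halving dose of the theta run came to 5.52 M·s, against my 5.78 M·s from the beta run. The flask holds Z2, and the beta run has the same charge of Z as the theta run, so the tying up of two Z as Z2 was already inside my halving dose. In the theta run without that tying up, J reached 55.6 % of the Z charged, and the halving dose fell to 1.61 M·s.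

The runs are calculated with made-up constants, noise included.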